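**Plan**

Rings: A = benzo ring, B = dihydrofuran ring, C = syringyl ring. The retrosynthesis first cuts the C5–propenyl bond (cross-coupling at a bromide), then O1–C2 and C3a–C3 of ring B together. This leaves a 4-bromoguaiacol raised to its o-quinone monoketal and (E)-4-propenylsyringol.
Enabling feature: the free hydroxyl on C4′ of ring C, para to C2, makes the propenyl β-carbon (future C3) a vinylogous phenol nucleophile and turns C2 into a p-quinone methide carbon as soon as C3a–C3 exists. The O1/C7-OMe pair of ring A lets ring A be dearomatized to a dienone ketal whose CH ortho to the carbonyl (future C3a) is electrophilic.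
Forward: rings A and C are bought, ring B is closed in one operation by a formal [3+2] union, and the propenyl chain is joined last at the bromine that first served as para-blocking group.
Stereochemistry: C3 comes from a chiral Brønsted acid (chiral counter-anion) in the C–C bond formation; C2 is relayed from C3 as the trans isomer by reversible ring closure; the E alkenes come from thermodynamic isomerization and a stereodefined boronate.

Key step: step 3

Remark: the absolute sense of induction of the chiral acid in step 3 cannot be derived from first principles; whichever antipode of the acid delivers the drawn enantiomer in the screen is used.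

**Step 1**
Reactants: 1 4-allyl-2,6-dimethoxyphenol
Product: 2 (E)-2,6-dimethoxy-4-(prop-1-en-1-yl)phenol
Conditions: RuClH(CO)(PPh3)3 (1 mol%), toluene, 80 °C
Reagents that add atoms: none
Why: The Ru–H bond of RuClH(CO)(PPh3)3 adds to the allyl double bond and β-hydride elimination returns it in conjugation with the arene (metal hydride olefin isomerization); the conjugated E isomer is the thermodynamic product and the free phenol is tolerated.

**Step 2**
Reactants: 3 4-bromo-2-methoxyphenol
Product: 4 4-bromo-6,6-dimethoxycyclohexa-2,4-dien-1-one
Conditions: PhI(OAc)2 (1.1 equiv), MeOH, 0 °C; NaHCO3 work-up, used promptly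
Reagents that add atoms: methanol, CO
Why: Oxidative dearomatization of a 2-methoxyphenol with PhI(OAc)2: the aryloxy-iodane collapses to a phenoxonium ion that methanol captures at the methoxy-bearing carbon (masked o-benzoquinone formation), and the bromine at C4 retards the Diels–Alder dimerization of such dienone ketals.

**Step 3**
Reactants: 4 4-bromo-6,6-dimethoxycyclohexa-2,4-dien-1-one; 2 (E)-2,6-dimethoxy-4-(prop-1-en-1-yl)phenol
Product: 7 4-[(2S,3S)-5-bromo-7-methoxy-3-methyl-2,3-dihydro-1-benzofuran-2-yl]-2,6-dimethoxyphenol, via phenoxonium ion 5 (not isolated), via p-quinone methide 6 (not isolated)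
Conditions: 3,3′-bis(2,4,6-triisopropylphenyl)-BINOL N-triflylphosphoramide (10 mol%, whichever antipode gives 7), 5 Å MS, toluene/CH2Cl2, −40 °C, 4 (1.3 equiv) added slowly
Reagents that add atoms: none
Why: Proposed new method: the chiral acid ionizes ketal 4 with loss of methanol to the 2-methoxyphenoxonium (O-methyl o-quinone) ion 5, held as a contact ion pair by the phosphoramide anion, which also hydrogen-bonds the free 4-hydroxyl of 2; the propenyl β-carbon of 2, a vinylogous para position of that phenol, adds to the ring CH ortho to the carbonyl of 5, and proton loss with rearomatization gives the neutral p-quinone methide 6, whose new phenol adds to the methide carbon. The closest known reaction type is the Brønsted acid-promoted formal [3+2] coupling of quinone monoacetals with β-methylstyrenes to trans-2-aryl-3-methyl-2,3-dihydrobenzofurans, here joined to the asymmetric counter-anion control that chiral phosphoric acids exert on quinone imine ketals and on p-quinone methides. Ring B closes by a 5-exo-trig oxa-1,6-addition (oxa-Michael) of O1 to C2. C3 is set in the C–C bond-forming step by the enantiofacial choice at the alkene β-carbon inside the chiral ion pair, and C2 is set relative to C3 as the trans isomer, both kinetically (methyl and aryl anti in the closure) and thermodynamically, because the acid keeps the C2–O1 bond in equilibrium with 6 while C3 cannot epimerize. The step needs attack at the ortho CH of 5 and not at its para or conjugate positions, and C-attack through the alkene and not O-attack: the bromine blocks the para carbon so that only the ortho adduct can lose a proton and rearomatize, both ortho positions of 2 carry methoxyl groups, and the low temperature keeps the thermal Diels–Alder reaction of dienone 4 with the alkene out of play.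

**Step 4**
Reactants: 7 4-[(2S,3S)-5-bromo-7-methoxy-3-methyl-2,3-dihydro-1-benzofuran-2-yl]-2,6-dimethoxyphenol; 8 4,4,5,5-tetramethyl-2-[(1E)-prop-1-en-1-yl]-1,3,2-dioxaborolane
Product: 9 4-[(2S,3S)-7-methoxy-3-methyl-5-[(1E)-prop-1-en-1-yl]-2,3-dihydro-1-benzofuran-2-yl]-2,6-dimethoxyphenol (odoratisol A)
Conditions: Pd(OAc)2 (3 mol%), SPhos (6 mol%), K3PO4 (3 equiv), THF/H2O, 50 °C
Reagents that add atoms: (E)-prop-1-enylboronic acid pinacol ester (compound 8), C/C=C/B1OC(C)(C)C(C)(C)O1
Why: Suzuki–Miyaura coupling: the electron-rich dialkylbiarylphosphine drives oxidative addition of the aryl bromide to zerovalent palladium, transmetalation and reductive elimination keep the E geometry of the boronate, and the mild base and temperature should leave the free phenol and both stereocenters untouched.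

**Compound list**

1 | 4-allyl-2,6-dimethoxyphenol | C=CCc1cc(OC)c(O)c(OC)c1 | starting material
2 | (E)-2,6-dimethoxy-4-(prop-1-en-1-yl)phenol | C/C=C/c1cc(OC)c(O)c(OC)c1 | intermediate
3 | 4-bromo-2-methoxyphenol | COc1cc(Br)ccc1O | starting material
4 | 4-bromo-6,6-dimethoxycyclohexa-2,4-dien-1-one | O=C1C=CC(Br)=CC1(OC)OC | intermediate
5 | 4-bromo-2-methoxyphenoxonium ion (cation of the ion pair with the chiral phosphoramide anion) | O=C1C=CC(Br)=CC1=[O+]C | intermediate (not isolated)
6 | 4-[(2R)-2-(5-bromo-2-hydroxy-3-methoxyphenyl)propylidene]-2,6-dimethoxycyclohexa-2,5-dien-1-one | COC1=CC(=C[C@@H](C)c2cc(Br)cc(OC)c2O)C=C(OC)C1=O | intermediate (not isolated)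
7 | 4-[(2S,3S)-5-bromo-7-methoxy-3-methyl-2,3-dihydro-1-benzofuran-2-yl]-2,6-dimethoxyphenol | Brc1cc(OC)c2c(c1)[C@H](C)[C@@H](c1cc(OC)c(O)c(OC)c1)O2 | intermediate
8 | 4,4,5,5-tetramethyl-2-[(1E)-prop-1-en-1-yl]-1,3,2-dioxaborolane | C/C=C/B1OC(C)(C)C(C)(C)O1 | starting material
9 | odoratisol A, 4-[(2S,3S)-7-methoxy-3-methyl-5-[(1E)-prop-1-en-1-yl]-2,3-dihydro-1-benzofuran-2-yl]-2,6-dimethoxyphenol | C/C=C/c1cc(OC)c2c(c1)[C@H](C)[C@@H](c1cc(OC)c(O)c(OC)c1)O2 | target

**Step count**

Total steps: 4. Longest linear sequence: 3 steps (3 → 4 → 7 → 9); the one-step branch 1 → 2 joins at step 3.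

**Steps most likely to fail**

Step 3 (proposed new method). Two processes are at risk. The first is insufficient enantiofacial discrimination at the propenyl β-carbon, because the hydrogen-bonded hydroxyl sits seven atoms from the carbon that becomes C3. The second is diversion of the ion pair into conjugate or ipso addition, or acid-catalysed self-dimerization of the propenylphenol. The fallback uses known chemistry and sets out from compound 2. A biomimetic oxidative cross-coupling with commercial (E)-isoeugenol (C/C=C/c1ccc(O)c(OC)c1, in excess) and Ag2O in toluene/acetone at room temperature should give the racemic trans compound, that is 9 together with its (2R,3R)-enantiomer F1. The sequence is one-electron oxidation of both phenols, 8–5′ radical coupling and closure of the quinone methide; compound 2 can take part only through its β-carbon because both its ortho positions are blocked. Preparative chromatography on a chiral stationary phase (cellulose tris(3,5-dimethylphenylcarbamate)) then separates the two. The fallback comes back to the route at compound 9, so steps 2 and 4 are not needed.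

Step 2. The process at risk is Diels–Alder self-dimerization and hydrolytic loss of the ketal while the dienone is concentrated and stored. The fallback sets out from compound 3. A Wessely acetoxylation (Pb(OAc)4, AcOH/CH2Cl2, 0 °C) should give the o-quinol acetate 6-acetoxy-4-bromo-6-methoxycyclohexa-2,4-dien-1-one F2, a class of dienone that is slower to dimerize. It is taken into step 3 in place of 4, where acetate is the better leaving group and the same ion 5 should form. The fallback comes back to the route at compound 7.

Step 4. The process at risk is base-triggered opening of ring B through the phenoxide to the p-quinone methide, with epimerization at C2 and irreversible tautomerization to a stilbene, and protodeboronation of the alkenylboronate. The fallback sets out from compound 7. A Stille coupling with allyltributylstannane under neutral conditions (Pd(PPh3)4, toluene, 100 °C) should give 4-[(2S,3S)-7-methoxy-3-methyl-5-(prop-2-en-1-yl)-2,3-dihydro-1-benzofuran-2-yl]-2,6-dimethoxyphenol F3. Its allyl group is then moved into conjugation with RuClH(CO)(PPh3)3 in toluene at 80 °C, as in step 1. The fallback comes back to the route at compound 9.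

**Further compounds**

F1 | step 3 | 4-[(2R,3R)-7-methoxy-3-methyl-5-[(1E)-prop-1-en-1-yl]-2,3-dihydro-1-benzofuran-2-yl]-2,6-dimethoxyphenol | C/C=C/c1cc(OC)c2c(c1)[C@@H](C)[C@H](c1cc(OC)c(O)c(OC)c1)O2
F2 | step 2 | 6-acetoxy-4-bromo-6-methoxycyclohexa-2,4-dien-1-one (racemic) | CC(=O)OC1(OC)C=C(Br)C=CC1=O
F3 | step 4 | 4-[(2S,3S)-7-methoxy-3-methyl-5-(prop-2-en-1-yl)-2,3-dihydro-1-benzofuran-2-yl]-2,6-dimethoxyphenol | C=CCc1cc(OC)c2c(c1)[C@H](C)[C@@H](c1cc(OC)c(O)c(OC)c1)O2
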